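## Retrosynthetic overview

- Feature: in the dihydrofuran ring O1–C2–C3–C3a–C7a, C3 is bonded to arene carbon C3a and carries a one-carbon substituent. This pattern arises when benzo carbon C4a of a 7-oxygenated (2S)-flavanone moves from the carbonyl carbon C4 to C3: C4 becomes the C3 methyl carbon, and C2 (O, aryl, H) is carried over unchanged.
- Target ⇐ trans methyl 5-bromo-6-pivaloyloxy-2-aryl-2,3-dihydrobenzofuran-3-carboxylate: CO2Me → CH2OH → CH2I → CH3, and C5–Br → C5–allyl (Stille).
- That ester ⇐ (S)-6-bromo-7-pivaloyloxy-3',4',5'-trimethoxyflavanone by an iodine(III)-induced 1,2-aryl shift with ring contraction (forms C3–C3a, sets C3 trans to C2).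
- Flavanone ⇐ 6-bromo-7-pivaloyloxychromone + 3,4,5-trimethoxyphenylboronic acid (enantioselective 1,4-addition sets C2); chromone ⇐ 5-bromo-2,4-dihydroxyacetophenone + one carbon (enaminone).
- Ring order: γ-pyranone ring (step 1), contracted to the dihydrofuran ring (step 4); both benzene rings are bought.

Key step: step 4

Assumption: the (R)-antipode of the pyridine–oxazoline ligand is taken to deliver the aryl group to the face that makes C2 S, by analogy with the sense of aryl delivery of this catalyst to cyclic enones; if a first run shows the opposite sense, the (S)-ligand is used and nothing else changes.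

## Route

Step 1
Reactants: 1 1-(5-bromo-2,4-dihydroxyphenyl)ethanone
Product: 3 6-bromo-7-hydroxy-4H-chromen-4-one, via enaminone 2 (not isolated)
Conditions: Me2NCH(OMe)2 (1.5 equiv), PhMe, 90 °C; then conc. HCl, CH2Cl2, 40 °C
Reagents that add atoms: N,N-dimethylformamide dimethyl acetal, COC(OC)N(C)C
Why: Condensation of the acetyl methyl group with the amide acetal gives the β-dimethylaminoenone, and acid then promotes addition of the ortho phenol to its β-carbon and loss of dimethylamine to close the γ-pyranone (enaminone route to chromones); the reagent excess is kept small so that the 4-hydroxyl is not methylated.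

Step 2
Reactants: 3 6-bromo-7-hydroxy-4H-chromen-4-one
Product: 4 6-bromo-4-oxo-4H-chromen-7-yl pivalate
Conditions: PivCl (1.2 equiv), Et3N, DMAP (cat.), CH2Cl2, 0 °C to rt
Reagents that add atoms: pivaloyl chloride, CC(C)(C)C(=O)Cl
Why: DMAP-catalysed acylation of the only free phenol gives an ester that makes the chromone more electrophilic, survives acidic methanol and shields the phenol from iodine(III) in step 4.

Step 3
Reactants: 4 6-bromo-4-oxo-4H-chromen-7-yl pivalate; 5 3,4,5-trimethoxyphenylboronic acid
Product: 6 (S)-6-bromo-4-oxo-2-(3,4,5-trimethoxyphenyl)chroman-7-yl pivalate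
Conditions: Pd(OCOCF3)2 (5 mol%), (R)-t-BuPyOx (6 mol%), NH4PF6 (30 mol%), H2O (5 equiv), ClCH2CH2Cl, 60 °C, air; recrystallisation to raise ee if needed
Reagents that add atoms: 3,4,5-trimethoxyphenylboronic acid (5), COc1cc(B(O)O)cc(OC)c1OC
Why: Pd(II)/pyridine–oxazoline-catalysed asymmetric conjugate addition of an arylboronic acid to a chromone (transmetalation, enantioselective carbopalladation of C2=C3, protonolysis of the Pd enolate) sets C2 under control of the ligand's tert-butyl group; the catalyst stays Pd(II), so C–Br is untouched, and the mildly acidic medium prevents chalcone opening of the flavanone.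

Step 4
Reactants: 6 (S)-6-bromo-4-oxo-2-(3,4,5-trimethoxyphenyl)chroman-7-yl pivalate
Product: 9 methyl (2S,3S)-5-bromo-6-(pivaloyloxy)-2-(3,4,5-trimethoxyphenyl)-2,3-dihydrobenzofuran-3-carboxylate, via enol ether 7 (not isolated), via iodane ketal 8 (not isolated)
Conditions: PhI(OAc)2 (1.2 equiv), conc. H2SO4 (0.5 equiv), HC(OMe)3, 0 °C to rt
Reagents that add atoms: trimethyl orthoformate, COC(OC)OC; (diacetoxyiodo)benzene, CC(=O)OI(OC(C)=O)c1ccccc1 (atoms only in intermediate 8)
Why: In acidic trimethyl orthoformate the ketone is converted through its dimethyl ketal into the 4-methoxy-2H-chromene 7, whose C3 is attacked by the iodane on the face anti to the C2 aryl group while methanol adds at C4, giving the trans C3 λ3-iodane ketal 8. Its equatorial C3–I bond is antiperiplanar to the C4–C4a ring bond, so benzo carbon C4a shifts from C4 to C3 with loss of iodobenzene (a semipinacol-type 1,2-aryl shift through a phenonium-like bridged transition state), and the C4 dimethoxycarbenium ion gives the methyl ester by loss of a methyl group to acetate. The closest known reaction is the iodine(III)- or thallium(III)-mediated oxidative rearrangement of flavanones in trimethyl orthoformate to trans methyl 2-aryl-2,3-dihydrobenzofuran-3-carboxylates. The dihydrofuran ring is closed by contraction, not by cyclisation: C4a bridges onto C3 (formally a 3-exo attack on the carbon bearing iodine) and C4–C4a breaks, which forms C3–C3a and turns the six-membered ring into the five-membered one. C3 is set by inversion at the carbon that bore the iodane, which had been placed anti to the C2 aryl, so the ester ends up trans to the aryl (also the thermodynamically preferred arrangement); C2 is not involved and keeps its configuration because no enolate or chalcone forms in the acidic medium. The step needs migration of C4a in preference to migration of the C2 aryl (isoflavone) or elimination to the flavone; this is secured by the two ketal oxygens at C4, the ortho ring oxygen and para pivaloyloxy group on C4a and the alignment of the equatorial iodane, while the pivalate keeps the phenol from being oxidised.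

Step 5
Reactants: 9 methyl (2S,3S)-5-bromo-6-(pivaloyloxy)-2-(3,4,5-trimethoxyphenyl)-2,3-dihydrobenzofuran-3-carboxylate
Product: 10 methyl (2S,3S)-5-allyl-6-(pivaloyloxy)-2-(3,4,5-trimethoxyphenyl)-2,3-dihydrobenzofuran-3-carboxylate
Conditions: allylSnBu3 (1.5 equiv), Pd(PPh3)4 (5 mol%), PhMe (degassed), 100 °C
Reagents that add atoms: allyltributylstannane, C=CC[Sn](CCCC)(CCCC)CCCC
Why: Stille cross-coupling of the aryl bromide with the allylstannane runs without base, so the epimerisable β-aryloxy ester at C3 and the pivalate are not disturbed and no stereocentre is touched.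

Step 6
Reactants: 10 methyl (2S,3S)-5-allyl-6-(pivaloyloxy)-2-(3,4,5-trimethoxyphenyl)-2,3-dihydrobenzofuran-3-carboxylate
Product: 11 (2S,3R)-5-allyl-3-(hydroxymethyl)-2-(3,4,5-trimethoxyphenyl)-2,3-dihydrobenzofuran-6-ol
Conditions: LiAlH4 (3 equiv), THF, 0 °C to rt; aq. Rochelle salt work-up
Reagents that add atoms: none
Why: Hydride reduction takes the methyl ester to the primary alcohol and cleaves the aryl pivalate in the same operation; addition to the ester is faster than enolisation, so C3 is neither epimerised nor opened, and the terminal alkene is inert (the descriptor at C3 changes only through CIP priorities).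

Step 7
Reactants: 11 (2S,3R)-5-allyl-3-(hydroxymethyl)-2-(3,4,5-trimethoxyphenyl)-2,3-dihydrobenzofuran-6-ol
Product: 12 (2S,3S)-5-allyl-3-(iodomethyl)-2-(3,4,5-trimethoxyphenyl)-2,3-dihydrobenzofuran-6-ol
Conditions: PPh3 (1.3 equiv), imidazole (1.5 equiv), I2 (1.25 equiv), CH2Cl2, 0 °C (reagent preformed); then 11, 0 °C to rt
Reagents that add atoms: iodine, II
Why: Appel-type iodination is selective because only the aliphatic alkoxyphosphonium can be displaced by iodide (SN2 at the primary carbon) while the phenol is returned unchanged; preforming the phosphonium iodide keeps free iodine away from the 2-allylphenol.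

Step 8
Reactants: 12 (2S,3S)-5-allyl-3-(iodomethyl)-2-(3,4,5-trimethoxyphenyl)-2,3-dihydrobenzofuran-6-ol
Product: 13 (2S,3S)-5-allyl-3-methyl-2-(3,4,5-trimethoxyphenyl)-2,3-dihydrobenzofuran-6-ol
Conditions: Bu3SnH (1.5 equiv), AIBN (10 mol%), PhMe, 80 °C; KF work-up
Reagents that add atoms: none
Why: Radical-chain hydrodeiodination with tin hydride gives a primary radical that is quenched by Sn–H much faster than it can undergo aryl shift or ring opening; the neutral medium forms no phenoxide and leaves the alkene and both stereocentres untouched.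

## Compound list

1 | 1-(5-bromo-2,4-dihydroxyphenyl)ethanone | CC(=O)c1cc(Br)c(O)cc1O | starting material
2 | (E)-1-(5-bromo-2,4-dihydroxyphenyl)-3-(dimethylamino)prop-2-en-1-one | CN(C)/C=C/C(=O)c1cc(Br)c(O)cc1O | intermediate
3 | 6-bromo-7-hydroxy-4H-chromen-4-one | O=c1ccoc2cc(O)c(Br)cc12 | intermediate
4 | 6-bromo-4-oxo-4H-chromen-7-yl pivalate | CC(C)(C)C(=O)Oc1cc2occc(=O)c2cc1Br | intermediate
5 | 3,4,5-trimethoxyphenylboronic acid | COc1cc(B(O)O)cc(OC)c1OC | starting material
6 | (S)-6-bromo-4-oxo-2-(3,4,5-trimethoxyphenyl)chroman-7-yl pivalate | Brc1cc2c(cc1OC(=O)C(C)(C)C)O[C@H](c1cc(OC)c(OC)c(OC)c1)CC2=O | intermediate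
7 | (S)-6-bromo-4-methoxy-2-(3,4,5-trimethoxyphenyl)-2H-chromen-7-yl pivalate | Brc1cc2c(cc1OC(=O)C(C)(C)C)O[C@H](c1cc(OC)c(OC)c(OC)c1)C=C2OC | intermediate
8 | (2R,3R)-3-[acetoxy(phenyl)-λ3-iodanyl]-6-bromo-4,4-dimethoxy-2-(3,4,5-trimethoxyphenyl)chroman-7-yl pivalate (2,3-trans; C2 has the same spatial arrangement as in 6) | Brc1cc2c(cc1OC(=O)C(C)(C)C)O[C@H](c1cc(OC)c(OC)c(OC)c1)[C@@H](I(OC(C)=O)c1ccccc1)C2(OC)OC | intermediate
9 | methyl (2S,3S)-5-bromo-6-(pivaloyloxy)-2-(3,4,5-trimethoxyphenyl)-2,3-dihydrobenzofuran-3-carboxylate (trans) | Brc1cc2c(cc1OC(=O)C(C)(C)C)O[C@H](c1cc(OC)c(OC)c(OC)c1)[C@H]2C(=O)OC | intermediate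
10 | methyl (2S,3S)-5-allyl-6-(pivaloyloxy)-2-(3,4,5-trimethoxyphenyl)-2,3-dihydrobenzofuran-3-carboxylate | C=CCc1cc2c(cc1OC(=O)C(C)(C)C)O[C@H](c1cc(OC)c(OC)c(OC)c1)[C@H]2C(=O)OC | intermediate
11 | (2S,3R)-5-allyl-3-(hydroxymethyl)-2-(3,4,5-trimethoxyphenyl)-2,3-dihydrobenzofuran-6-ol | C=CCc1cc2c(cc1O)O[C@H](c1cc(OC)c(OC)c(OC)c1)[C@H]2CO | intermediate
12 | (2S,3S)-5-allyl-3-(iodomethyl)-2-(3,4,5-trimethoxyphenyl)-2,3-dihydrobenzofuran-6-ol | C=CCc1cc2c(cc1O)O[C@H](c1cc(OC)c(OC)c(OC)c1)[C@H]2CI | intermediate
13 | (2S,3S)-5-allyl-3-methyl-2-(3,4,5-trimethoxyphenyl)-2,3-dihydrobenzofuran-6-ol (trans) | C=CCc1cc2c(cc1O)O[C@H](c1cc(OC)c(OC)c(OC)c1)[C@H]2C | target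

## Step count and risks

Total step count: 8. Longest linear sequence: 8 steps (1 to 13).

**Step 4 (ring contraction).** The C2 aryl group may migrate in place of the ring carbon (2,3-shift towards an isoflavone), the iodane intermediate may eliminate to the flavone, the iodane may attack the trimethoxyphenyl ring, or acid may ionise the benzylic C2–O bond and erode the enantiomeric purity. The fallback keeps the same C4a shift but drives it by a photochemical Wolff rearrangement. It sets out from 6: the lithium enolate (LiHMDS, THF, −78 °C) is acylated with 2,2,2-trifluoroethyl trifluoroacetate to the 3-trifluoroacetyl flavanone F1. Detrifluoroacetylative diazo transfer (MsN3, Et3N, MeCN) then gives the 3-diazoflavanone F2. Irradiation of F2 in methanol (350 nm) expels nitrogen, C4a migrates to the carbene carbon C3, and the ring-contracted ketene is trapped by methanol. The cis/trans ester mixture is equilibrated to the trans isomer with catalytic DBU in methanol at 0 °C, and the route is rejoined at 9.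

**Step 3 (asymmetric conjugate addition).** The acyloxy-substituted chromone may react sluggishly, the electron-rich boronic acid may protodeboronate or homocouple, and the facial selectivity or its sense may fall short. The fallback gives up catalytic asymmetric induction for a racemic synthesis with resolution. It sets out from 1: acid-mediated Claisen–Schmidt condensation with 3,4,5-trimethoxybenzaldehyde (SOCl2, EtOH, rt) gives the 2'-hydroxychalcone F3. Oxa-Michael closure (NaOAc, EtOH, reflux) gives the racemic 7-hydroxyflavanone F4, and pivaloylation as in step 2 gives the racemic flavanone pivalate F5. Preparative chromatography on a chiral stationary phase (SFC) separates the enantiomers, and the (S)-enantiomer rejoins the route at 6.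

**Step 7 (iodination beside a free 2-allylphenol).** Iodine may add to the allyl group with ring closure by the phenol (iodoetherification). The para-hydroxy-substituted arene carbon C3a may also take part in the displacement at the primary carbon, giving rearranged or ring-expanded material here or in step 8. The fallback masks the phenol as a non-donating sulfonate and uses hydride displacement in place of halide and radical chemistry. It sets out from 11: TsCl (2.5 equiv), Et3N and DMAP in CH2Cl2 give the bis-tosylate F6. NaBH4 in DMSO at 60 °C displaces only the primary alkyl tosylate to give the 3-methyl aryl tosylate F7. KOH in aqueous methanol at 60 °C cleaves the aryl tosylate, and the route is rejoined at target 13.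

Further compounds

F1 | step 4 | (2S)-6-bromo-4-oxo-3-(trifluoroacetyl)-2-(3,4,5-trimethoxyphenyl)chroman-7-yl pivalate (C3 epimers, largely enolised) | Brc1cc2c(cc1OC(=O)C(C)(C)C)O[C@H](c1cc(OC)c(OC)c(OC)c1)C(C(=O)C(F)(F)F)C2=O
F2 | step 4 | (2R)-6-bromo-3-diazo-4-oxo-2-(3,4,5-trimethoxyphenyl)chroman-7-yl pivalate (same spatial arrangement at C2 as in 6) | Brc1cc2c(cc1OC(=O)C(C)(C)C)O[C@H](c1cc(OC)c(OC)c(OC)c1)C(=[N+]=[N-])C2=O
F3 | step 3 | (E)-1-(5-bromo-2,4-dihydroxyphenyl)-3-(3,4,5-trimethoxyphenyl)prop-2-en-1-one | COc1cc(/C=C/C(=O)c2cc(Br)c(O)cc2O)cc(OC)c1OC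
F4 | step 3 | racemic 6-bromo-7-hydroxy-2-(3,4,5-trimethoxyphenyl)chroman-4-one | O=C1CC(c2cc(OC)c(OC)c(OC)c2)Oc2cc(O)c(Br)cc21
F5 | step 3 | racemic 6-bromo-4-oxo-2-(3,4,5-trimethoxyphenyl)chroman-7-yl pivalate | CC(C)(C)C(=O)Oc1cc2c(cc1Br)C(=O)CC(c1cc(OC)c(OC)c(OC)c1)O2
F6 | step 7 | [(2S,3R)-5-allyl-6-(tosyloxy)-2-(3,4,5-trimethoxyphenyl)-2,3-dihydrobenzofuran-3-yl]methyl 4-methylbenzenesulfonate | C=CCc1cc2c(cc1OS(=O)(=O)c1ccc(C)cc1)O[C@H](c1cc(OC)c(OC)c(OC)c1)[C@H]2COS(=O)(=O)c1ccc(C)cc1
F7 | step 7 | (2S,3S)-5-allyl-3-methyl-2-(3,4,5-trimethoxyphenyl)-2,3-dihydrobenzofuran-6-yl 4-methylbenzenesulfonate | C=CCc1cc2c(cc1OS(=O)(=O)c1ccc(C)cc1)O[C@H](c1cc(OC)c(OC)c(OC)c1)[C@H]2C
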